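**Retrosynthetic overview**
1. Target ⇒ macrocyclic 13-ketone (enone): C13 and the 11,12-oxirane are set last by CBS reduction, matched titanium–tartrate epoxidation and Mitsunobu inversion with acetic acid.
2. Key step: a gold-catalysed intramolecular hydroalkoxylation of a terminal enyne by a 3-(hydroxymethyl)butenolide gives a 16-membered allyl vinyl ether, whose Claisen ring contraction forms C1–C14, the C1 stereocentre, the 14-membered carbocycle and the α-methylene lactone together (not the usual C1–C2 allylation macrocyclisation).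
3. Seco compound ⇒ (2E,6E)-farnesyl acetate: the E-methyl terminus becomes aldehyde then alkyne (C13≡C14); the allylic acetate terminus becomes an enal, then asymmetric alkynylation (C2), trans-hydroalumination/iodination and carbonylative lactonisation.
4. Ring order: butenolide (five-membered) → transient 16-membered cyclic enol ether → 14-membered carbocycle → oxirane.

Assumption: cembrane numbering is used for the macrocycles (ring C1–C14, C1 = ring-fusion CH, C2 = lactone O–CH, methyls on C4/C8/C12, C15 = α-carbon, C16 = C=O, C17 = exocyclic CH2); the target is then (1R,2S,3E,7E,11R,12S,13S).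

**Route**

Step 1
Reactants: 1 (2E,6E)-farnesyl acetate
Product: 2 (2E,6E,10E)-12-hydroxy-3,7,11-trimethyldodeca-2,6,10-trien-1-yl acetate
Conditions: SeO2 (0.3 equiv), salicylic acid (0.1 equiv), t-BuOOH (70% aq., 3.5 equiv), CH2Cl2, rt
Reagents that add atoms: tert-butyl hydroperoxide CC(C)(C)OO (oxygen relayed through catalytic SeO2 O=[Se]=O)
Why: Sharpless–Umbreit selenium dioxide allylic oxidation (ene reaction then [2,3]-sigmatropic shift) is selective for the E-methyl of the terminal trisubstituted alkene and gives the (E)-allylic alcohol.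

Step 2
Reactants: 2 (2E,6E,10E)-12-hydroxy-3,7,11-trimethyldodeca-2,6,10-trien-1-yl acetate
Product: 3 (2E,6E,10E)-3,7,11-trimethyl-12-oxododeca-2,6,10-trien-1-yl acetate
Conditions: MnO2 (15 equiv), CH2Cl2, rt
Reagents that add atoms: none
Why: MnO2 oxidation of a primary allylic alcohol gives the (E)-enal without touching the acetate or the isolated alkenes.

Step 3
Reactants: 3 (2E,6E,10E)-3,7,11-trimethyl-12-oxododeca-2,6,10-trien-1-yl acetate
Product: 5 (2E,6E,10E)-3,7,11-trimethyltrideca-2,6,10-trien-12-yn-1-ol, via hydroxy enal 4 (not isolated)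
Conditions: Ohira–Bestmann reagent (1.5 equiv), K2CO3 (3 equiv), MeOH, 0 °C → rt
Reagents that add atoms: dimethyl (1-diazo-2-oxopropyl)phosphonate COP(=O)(OC)C(=[N+]=[N-])C(C)=O
Why: Ohira–Bestmann (Seyferth–Gilbert) homologation turns the enal into the terminal enyne (the new carbon is C14) while the same K2CO3/MeOH medium transesterifies the allylic acetate, freeing the alcohol in one flask.

Step 4
Reactants: 5 (2E,6E,10E)-3,7,11-trimethyltrideca-2,6,10-trien-12-yn-1-ol
Product: 8 (2E,6E,10E)-3,7,11-trimethyl-13-(trimethylsilyl)trideca-2,6,10-trien-12-yn-1-ol, via dilithio alkoxide acetylide 6 (not isolated), via bis-silyl ether 7 (not isolated)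
Conditions: n-BuLi (2.2 equiv), THF, −78 °C; Me3SiCl (2.4 equiv), −78 °C → rt; then citric acid, MeOH, rt
Reagents that add atoms: chlorotrimethylsilane C[Si](C)(C)Cl
Why: double deprotonation/silylation followed by selective solvolysis of the labile O–Si bond leaves a C-silyl alkyne (protecting-group step), so the enyne terminus cannot compete in the later zinc alkynylation, hydroalumination and palladium steps.

Step 5
Reactants: 8 (2E,6E,10E)-3,7,11-trimethyl-13-(trimethylsilyl)trideca-2,6,10-trien-12-yn-1-ol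
Product: 9 (2E,6E,10E)-3,7,11-trimethyl-13-(trimethylsilyl)trideca-2,6,10-trien-12-ynal
Conditions: MnO2 (15 equiv), CH2Cl2, rt
Reagents that add atoms: none
Why: MnO2 allylic oxidation gives the (2E)-enal without isomerisation and leaves the silyl enyne intact.

Step 6
Reactants: 9 (2E,6E,10E)-3,7,11-trimethyl-13-(trimethylsilyl)trideca-2,6,10-trien-12-ynal; 10 tert-butyldimethyl(prop-2-yn-1-yloxy)silane
Product: 12 (4S,5E,9E,13E)-1-(tert-butyldimethylsilyloxy)-6,10,14-trimethyl-16-(trimethylsilyl)hexadeca-5,9,13-triene-2,15-diyn-4-ol, via alkynyl(methyl)zinc 11 (not isolated)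
Conditions: 10 (3 equiv), Me2Zn (3 equiv), (R,R)-ProPhenol (20 mol %), Ph3P=O (40 mol %), toluene, 4 °C; aq. NH4Cl
Reagents that add atoms: none
Why: ProPhenol dinuclear-zinc asymmetric alkynylation adds the alkynylzinc 1,2 to the enal inside the chiral dizinc pocket, and the (R,R)-ligand is chosen because its established facial sense gives the (S)-carbinol, which becomes C2 (S) of the target.

Step 7
Reactants: 12 (4S,5E,9E,13E)-1-(tert-butyldimethylsilyloxy)-6,10,14-trimethyl-16-(trimethylsilyl)hexadeca-5,9,13-triene-2,15-diyn-4-ol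
Product: 14 (2Z,4S,5E,9E,13E)-1-(tert-butyldimethylsilyloxy)-2-iodo-6,10,14-trimethyl-16-(trimethylsilyl)hexadeca-2,5,9,13-tetraen-15-yn-4-ol, via cyclic alkenylaluminate 13 (not isolated)
Conditions: NaAlH2(OCH2CH2OMe)2 (1.6 equiv), THF, −20 → 0 °C; then iodine (I2), THF, −78 °C
Reagents that add atoms: iodine II
Why: hydroxyl-directed trans-hydroalumination of the propargylic alcohol puts aluminium on the distal alkyne carbon in a five-membered oxa-aluminacycle and iodinolysis with retention gives the (Z)-iodoalkene with OH and iodine cis, the low temperature suppressing β-elimination of the silyloxy group and leaving the carbinol centre untouched.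

Step 8
Reactants: 14 (2Z,4S,5E,9E,13E)-1-(tert-butyldimethylsilyloxy)-2-iodo-6,10,14-trimethyl-16-(trimethylsilyl)hexadeca-2,5,9,13-tetraen-15-yn-4-ol
Product: 15 (5S)-3-[(tert-butyldimethylsilyloxy)methyl]-5-[(1E,5E,9E)-2,6,10-trimethyl-12-(trimethylsilyl)dodeca-1,5,9-trien-11-yn-1-yl]furan-2(5H)-one
Conditions: Pd(PPh3)4 (5 mol %), CO (2 atm), K2CO3 (2 equiv), THF, rt → 35 °C
Reagents that add atoms: carbon monoxide [C-]#[O+]
Why: palladium-catalysed carbonylative lactonisation (oxidative addition of the vinyl iodide to zerovalent palladium, CO insertion, capture of the acyl by the cis hydroxyl) closes the butenolide and supplies C16 without involving the stereocentre.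

Step 9
Reactants: 15 (5S)-3-[(tert-butyldimethylsilyloxy)methyl]-5-[(1E,5E,9E)-2,6,10-trimethyl-12-(trimethylsilyl)dodeca-1,5,9-trien-11-yn-1-yl]furan-2(5H)-one
Product: 16 (5S)-3-(hydroxymethyl)-5-[(1E,5E,9E)-2,6,10-trimethyldodeca-1,5,9-trien-11-yn-1-yl]furan-2(5H)-one
Conditions: Bu4NF (2.5 equiv), AcOH (2.5 equiv), THF, 0 °C → rt
Reagents that add atoms: none
Why: fluoride-mediated desilylation removes both the O-silyl and the alkynyl C-silyl group in one operation, the acetic acid buffer protecting the acidic C5–H of the butenolide from epimerisation.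

Step 10
Reactants: 16 (5S)-3-(hydroxymethyl)-5-[(1E,5E,9E)-2,6,10-trimethyldodeca-1,5,9-trien-11-yn-1-yl]furan-2(5H)-one
Product: 18 (1R,2S,3E,7E,11E)-13-oxocembra-3,7,11,15(17)-tetraen-16,2-olide, via macrocyclic enol ether 17 (not isolated)
Conditions: [Au(IPr)(NTf2)] (10 mol %; IPr = 1,3-bis(2,6-diisopropylphenyl)imidazol-2-ylidene), 4 Å molecular sieves, toluene, 90 °C, syringe-pump addition of 16 to 0.001 M
Reagents that add atoms: none
Why: Proposed new method: monovalent gold activates the terminal enyne for Markovnikov addition of the tethered primary allylic OH at C13, closing a 16-membered 2-alkoxy-1,3-diene (allyl vinyl ether) that undergoes an irreversible chair-like [3,3] Claisen ring contraction in which C14 bonds to the butenolide β-carbon on the face anti to the C2 alkenyl substituent, giving the trans (1R) ring fusion, the exocyclic methylene and the C13 ketone at once; the closest known reaction types are the intermolecular gold-catalysed hydroalkoxylation of alkynes by allylic alcohols with in situ Claisen rearrangement and Claisen ring contractions of macrocyclic allyl vinyl ethers.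

Step 11
Reactants: 18 (1R,2S,3E,7E,11E)-13-oxocembra-3,7,11,15(17)-tetraen-16,2-olide
Product: 19 (1R,2S,3E,7E,11E,13R)-13-hydroxycembra-3,7,11,15(17)-tetraen-16,2-olide
Conditions: (S)-2-methyl-CBS-oxazaborolidine (0.2 equiv), catecholborane (1.5 equiv), toluene, −78 °C; pH 7 buffer
Reagents that add atoms: none
Why: Corey–Bakshi–Shibata reduction with the α-methylalkenyl side as the large group gives the 13R allylic alcohol by reagent control (the same sense that gives (R)-1-phenylethanol), and catecholborane at −78 °C does not reduce the α-methylene lactone.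

Step 12
Reactants: 19 (1R,2S,3E,7E,11E,13R)-13-hydroxycembra-3,7,11,15(17)-tetraen-16,2-olide
Product: 20 (1R,2S,3E,7E,11R,12R,13R)-11,12-epoxy-13-hydroxycembra-3,7,15(17)-trien-16,2-olide
Conditions: Ti(OiPr)4 (0.2 equiv), D-(−)-diisopropyl tartrate (0.24 equiv), t-BuOOH (2 equiv, decane), 4 Å molecular sieves, CH2Cl2, −20 °C
Reagents that add atoms: tert-butyl hydroperoxide CC(C)(C)OO
Why: Sharpless asymmetric epoxidation in the matched sense (the 13R alcohol is the fast-reacting enantiomer with the D-tartrate) epoxidises only the allylic-alcohol alkene and gives the erythro epoxy alcohol with the oxirane configuration of the target (C12 is labelled R here only because the CIP ranking of C11 and C13 differs between alcohol and acetate).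

Step 13
Reactants: 20 (1R,2S,3E,7E,11R,12R,13R)-11,12-epoxy-13-hydroxycembra-3,7,15(17)-trien-16,2-olide
Product: 22 (1R,2S,3E,7E,11R,12S,13S)-13-acetoxy-11,12-epoxycembra-3,7,15(17)-trien-16,2-olide, via alkoxyphosphonium acetate 21 (not isolated)
Conditions: PPh3 (3 equiv), diisopropyl azodicarboxylate (3 equiv), AcOH (3 equiv), toluene, 0 °C → rt (betaine pre-formed before adding 20)
Reagents that add atoms: acetic acid CC(=O)O
Why: Mitsunobu reaction with acetic acid displaces the oxyphosphonium group by SN2 inversion, converting the erythro 13R alcohol directly into the threo 13S acetate of the target while the epoxide and α-methylene lactone are tolerated under these near-neutral conditions.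

**Compound list**

1 | (2E,6E)-farnesyl acetate | CC(=O)OC/C=C(\C)CC/C=C(\C)CCC=C(C)C | starting material
2 | (2E,6E,10E)-12-hydroxy-3,7,11-trimethyldodeca-2,6,10-trien-1-yl acetate | CC(=O)OC/C=C(\C)CC/C=C(\C)CC/C=C(\C)CO | intermediate
3 | (2E,6E,10E)-3,7,11-trimethyl-12-oxododeca-2,6,10-trien-1-yl acetate | CC(=O)OC/C=C(\C)CC/C=C(\C)CC/C=C(\C)C=O | intermediate
4 | (2E,6E,10E)-12-hydroxy-2,6,10-trimethyldodeca-2,6,10-trienal | OC/C=C(\C)CC/C=C(\C)CC/C=C(\C)C=O | intermediate (not isolated)
5 | (2E,6E,10E)-3,7,11-trimethyltrideca-2,6,10-trien-12-yn-1-ol | OC/C=C(\C)CC/C=C(\C)CC/C=C(\C)C#C | intermediate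
6 | dilithium alkoxide acetylide of 5 | [Li]OC/C=C(\C)CC/C=C(\C)CC/C=C(\C)C#C[Li] | intermediate (not isolated)
7 | trimethylsilyl ether of 8 (O,C-bis-silylated 5) | C[Si](C)(C)OC/C=C(\C)CC/C=C(\C)CC/C=C(\C)C#C[Si](C)(C)C | intermediate (not isolated)
8 | (2E,6E,10E)-3,7,11-trimethyl-13-(trimethylsilyl)trideca-2,6,10-trien-12-yn-1-ol | OC/C=C(\C)CC/C=C(\C)CC/C=C(\C)C#C[Si](C)(C)C | intermediate
9 | (2E,6E,10E)-3,7,11-trimethyl-13-(trimethylsilyl)trideca-2,6,10-trien-12-ynal | O=C/C=C(\C)CC/C=C(\C)CC/C=C(\C)C#C[Si](C)(C)C | intermediate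
10 | tert-butyldimethyl(prop-2-yn-1-yloxy)silane | C#CCO[Si](C)(C)C(C)(C)C | starting material
11 | [3-(tert-butyldimethylsilyloxy)prop-1-yn-1-yl](methyl)zinc | C[Zn]C#CCO[Si](C)(C)C(C)(C)C | intermediate (not isolated)
12 | (4S,5E,9E,13E)-1-(tert-butyldimethylsilyloxy)-6,10,14-trimethyl-16-(trimethylsilyl)hexadeca-5,9,13-triene-2,15-diyn-4-ol | O[C@H](C#CCO[Si](C)(C)C(C)(C)C)/C=C(\C)CC/C=C(\C)CC/C=C(\C)C#C[Si](C)(C)C | intermediate
13 | sodium bis(2-methoxyethoxy)aluminate in which Al is part of a five-membered ring with the C4 oxygen and the distal alkene carbon of 12 | [Na+].COCCO[Al-]1(OCCOC)O[C@@H](/C=C(\C)CC/C=C(\C)CC/C=C(\C)C#C[Si](C)(C)C)C=C1CO[Si](C)(C)C(C)(C)C | intermediate (not isolated)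
14 | (2Z,4S,5E,9E,13E)-1-(tert-butyldimethylsilyloxy)-2-iodo-6,10,14-trimethyl-16-(trimethylsilyl)hexadeca-2,5,9,13-tetraen-15-yn-4-ol | O[C@H](/C=C(\I)CO[Si](C)(C)C(C)(C)C)/C=C(\C)CC/C=C(\C)CC/C=C(\C)C#C[Si](C)(C)C | intermediate
15 | (5S)-3-[(tert-butyldimethylsilyloxy)methyl]-5-[(1E,5E,9E)-2,6,10-trimethyl-12-(trimethylsilyl)dodeca-1,5,9-trien-11-yn-1-yl]furan-2(5H)-one | CC(C)(C)[Si](C)(C)OCC1=C[C@H](/C=C(\C)CC/C=C(\C)CC/C=C(\C)C#C[Si](C)(C)C)OC1=O | intermediate
16 | (5S)-3-(hydroxymethyl)-5-[(1E,5E,9E)-2,6,10-trimethyldodeca-1,5,9-trien-11-yn-1-yl]furan-2(5H)-one | OCC1=C[C@H](/C=C(\C)CC/C=C(\C)CC/C=C(\C)C#C)OC1=O | intermediate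
17 | 16-membered cyclic allyl vinyl ether: the CH2O of the butenolide of 16 bonded to C13 of a C13(=C14H2) enol ether (2-alkoxy-1,3-diene), C2 (S) | C=C1OCC2=C[C@@H](OC2=O)/C=C(\C)CC/C=C(\C)CC/C=C1\C | intermediate (not isolated)
18 | (1R,2S,3E,7E,11E)-13-oxocembra-3,7,11,15(17)-tetraen-16,2-olide | C=C1C(=O)O[C@H]2/C=C(\C)CC/C=C(\C)CC/C=C(\C)C(=O)C[C@H]12 | intermediate
19 | (1R,2S,3E,7E,11E,13R)-13-hydroxycembra-3,7,11,15(17)-tetraen-16,2-olide | C=C1C(=O)O[C@H]2/C=C(\C)CC/C=C(\C)CC/C=C(\C)[C@H](O)C[C@H]12 | intermediate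
20 | (1R,2S,3E,7E,11R,12R,13R)-11,12-epoxy-13-hydroxycembra-3,7,15(17)-trien-16,2-olide | C=C1C(=O)O[C@H]2/C=C(\C)CC/C=C(\C)CC[C@H]3O[C@]3(C)[C@H](O)C[C@H]12 | intermediate
21 | 13-O-triphenylphosphonium acetate of 20 | C=C1C(=O)O[C@H]2/C=C(\C)CC/C=C(\C)CC[C@H]3O[C@]3(C)[C@H](O[P+](c4ccccc4)(c4ccccc4)c4ccccc4)C[C@H]12.CC(=O)[O-] | intermediate (not isolated)
22 | (1R,2S,3E,7E,11R,12S,13S)-13-acetoxy-11,12-epoxycembra-3,7,15(17)-trien-16,2-olide (CNP0146076.5) | C=C1C(=O)O[C@H]2/C=C(\C)CC/C=C(\C)CC[C@H]3O[C@]3(C)[C@@H](OC(C)=O)C[C@H]12 | target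

**Step count and risks**

Total step count: 13. Longest linear sequence: 13 steps (from 1; compound 10 is used as purchased).

Three steps most likely to fail:

Step 10 (gold-catalysed macrocyclising hydroalkoxylation/Claisen). The ring-closing C–O bond formation at high dilution may be too slow, or the trans selectivity at C1 may be poor. The fallback sets out from 16 and comes back at 18 by closing the ring under reversible acid catalysis instead. Treating 16 with [Au(IPr)(NTf2)] (2 mol %) in MeOH at rt lets the enyne take up two molecules of solvent (intermolecular hydroalkoxylation) to give the dimethyl ketal (5S)-5-[(1E,5E,9E)-11,11-dimethoxy-2,6,10-trimethyldodeca-1,5,9-trien-1-yl]-3-(hydroxymethyl)furan-2(5H)-one F1. Heating F1 at 0.001 M in toluene at 110 °C with 2,4-dinitrophenol (10 mol %) and 5 Å molecular sieves (Johnson ketal-Claisen) exchanges one methoxy group for the tethered CH2OH to give the macrocyclic mixed methyl ketal F2. Loss of methanol from F2 gives 17, and the irreversible Claisen ring contraction drains the equilibrium to 18.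

Step 12 (facial course of the epoxidation in the macrocycle). The ring conformation may block the erythro transition state, or enforce the threo sense for hydroxyl-directed epoxidation.

Step 13 (Mitsunobu inversion at a carbinol flanked by the fully substituted oxirane carbon, with PPh3 in the presence of an α-methylene lactone). The fallback sets out from 20 and comes back at 22 through a small, highly reactive sulfonate rather than an oxyphosphonium ion. Treating 20 with ClCH2SO2Cl and pyridine in CH2Cl2 at 0 °C gives the 13-O-chloromethanesulfonate of 20, F3. Displacement of F3 with CsOAc/18-crown-6 in toluene at 80 °C (SN2 inversion by a naked carboxylate) then gives 22.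

**Further compounds**

F1 | step 10 | (5S)-5-[(1E,5E,9E)-11,11-dimethoxy-2,6,10-trimethyldodeca-1,5,9-trien-1-yl]-3-(hydroxymethyl)furan-2(5H)-one | OCC1=C[C@H](/C=C(\C)CC/C=C(\C)CC/C=C(\C)C(C)(OC)OC)OC1=O
F2 | step 10 | macrocyclic mixed methyl ketal (C13 bearing OMe, CH3 and the butenolide CH2O) | COC1(C)OCC2=C[C@@H](OC2=O)/C=C(\C)CC/C=C(\C)CC/C=C1\C
F3 | step 13 | 13-O-chloromethanesulfonate of 20 | C=C1C(=O)O[C@H]2/C=C(\C)CC/C=C(\C)CC[C@H]3O[C@]3(C)[C@H](OS(=O)(=O)CCl)C[C@H]12
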